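**Direct plan and its weak points**

A direct plan would join acetophenone A1 and benzaldehyde A2, each carrying a 1,1-dimethylallyl ether and a silyl ether, by aldol addition to A3. It would close ring C through the O1–C2 bond to the racemic flavanone A4, resolve it, and move both allyl groups to C6 and C5' in one late double aromatic Claisen rearrangement to A5 before desilylation.
- The ring C closure by Mitsunobu etherification of an electron-rich benzylic β-hydroxy ketone would set C2 without any control and would compete with dehydration.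
- The kinetic resolution by transfer hydrogenation would correct C2 afterwards, so at best half of an advanced intermediate would be kept.
- The late double Claisen rearrangement would have to choose C5' over C3' on the finished skeleton, and its tertiary allyl ethers would first have to be made on a chelated, hindered phenol next to silyl groups that build nothing.

**Retrosynthetic overview**

1. Key cut at C2–C1': C2 is the β-carbon of the ring C enone and C1' is the ring B carbon ortho to O2' and para to O4'. A rhodium-catalysed asymmetric 1,4-addition of boronic acid 16 to chromone 10 forms this bond, sets C2 and joins the two prenylated halves; only acetal cleavage follows.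
2. Ring order: ring A is bought, ring C is closed on it first (6-endo oxa-Michael of ynone 9, no stereocentre), and ring B is attached last.
3. Chromone 10: the C6 prenyl group sits on the symmetry axis of resorcinol bis-ether 3. The unique para oxygen (later O1) comes from sterically controlled C–H borylation/oxidation, and either equivalent ortho carbon takes the formyl group (later C4), so a 6- versus 8-prenyl choice cannot arise.
4. Boronic acid 16: the two bromines of 4,6-dibromoresorcinol mark C5' (prenyl) and C1' (boron).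
5. There is no racemic ring closure, no resolution and no late sigmatropic step: C2 is made once, under catalyst control, in the bond-forming step.

Key step: step 9

Assumption 1: 1,3-bis(methoxymethoxy)benzene (1) is taken as purchasable; otherwise it would cost one extra step from resorcinol and MOMCl.
Assumption 2: (S)-MeO-F12-BIPHEP, i.e. (S)-(6,6'-dimethoxybiphenyl-2,2'-diyl)bis[bis(3,4,5-trifluorophenyl)phosphane], is assumed to deliver the aryl group to the Re face of C2, by analogy with the sense known for cyclic enones; the antipode would be used if a model chromone showed the opposite sense.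

**Route**

Step 1
Reactants: 1 1,3-bis(methoxymethoxy)benzene
Product: 3 1,3-bis(methoxymethoxy)-2-(3-methylbut-2-enyl)benzene, via aryllithium 2 (not isolated)
Conditions: n-BuLi (1.1 equiv), THF, 0 °C → rt; then CuBr·SMe2 (10 mol%), prenyl bromide (1.2 equiv), −78 °C → rt
Reagents that add atoms: 1-bromo-3-methylbut-2-ene (prenyl bromide), CC(C)=CCBr
Why: Directed ortho-metalation at the C–H between the two acetal oxygens, followed by copper-assisted SN2 allylation with the primary allylic bromide, is the standard entry to a 2-prenylresorcinol bis-ether and places the prenyl group on the symmetry axis.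

Step 2
Reactants: 3 1,3-bis(methoxymethoxy)-2-(3-methylbut-2-enyl)benzene
Product: 5 3,5-bis(methoxymethoxy)-4-(3-methylbut-2-enyl)phenol, via aryl pinacol boronate 4 (not isolated)
Conditions: [Ir(OMe)(cod)]2 (1.5 mol%), 4,4'-di-tert-butyl-2,2'-bipyridine (3 mol%), B2pin2 (0.55 equiv), THF, 70 °C; then 30% H2O2, aq NaOH, 0 °C
Reagents that add atoms: bis(pinacolato)diboron (boron of 4), CC1(C)OB(OC1(C)C)B1OC(C)(C)C(C)(C)O1; hydrogen peroxide, OO
Why: Iridium-catalysed aromatic C–H borylation is governed by sterics and should take the only ring C–H without an ortho substituent (para to the prenyl group), and alkaline peroxide oxidation of the boronate in the same flask should give the phenol without touching the unactivated trisubstituted alkene.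

Step 3
Reactants: 5 3,5-bis(methoxymethoxy)-4-(3-methylbut-2-enyl)phenol
Product: 7 6-hydroxy-2,4-bis(methoxymethoxy)-3-(3-methylbut-2-enyl)benzaldehyde, via salicyl alcohol 6 (not isolated)
Conditions: MgCl2 (1.5 equiv), Et3N (3.75 equiv), (CH2O)n (6 equiv), MeCN, reflux; cold dilute HCl work-up
Reagents that add atoms: paraformaldehyde (formaldehyde unit), C=O
Why: In this magnesium-mediated ortho-formylation (Casnati–Skattebøl) the magnesium phenoxide delivers formaldehyde only to an ortho carbon, a second formaldehyde oxidises the hydroxymethyl stage by Oppenauer-type hydride transfer, and because the two ortho positions of 5 are equivalent only one isomer can form, while the basic medium spares acetals and alkene.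

Step 4
Reactants: 7 6-hydroxy-2,4-bis(methoxymethoxy)-3-(3-methylbut-2-enyl)benzaldehyde
Product: 8 rac-1-[6-hydroxy-2,4-bis(methoxymethoxy)-3-(3-methylbut-2-enyl)phenyl]prop-2-yn-1-ol
Conditions: HC≡CMgBr (3 equiv), THF, −20 → 0 °C; aq NH4Cl; used crude
Reagents that add atoms: ethynylmagnesium bromide, C#C[Mg]Br
Why: Grignard 1,2-addition of the acetylide to the aldehyde, after a first equivalent has deprotonated the phenol, should give the propargylic alcohol, whose racemic carbinol centre is removed in the next step.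

Step 5
Reactants: 8 rac-1-[6-hydroxy-2,4-bis(methoxymethoxy)-3-(3-methylbut-2-enyl)phenyl]prop-2-yn-1-ol
Product: 10 5,7-bis(methoxymethoxy)-6-(3-methylbut-2-enyl)-4H-chromen-4-one, via ethynyl ketone 9 (not isolated)
Conditions: activated MnO2 (15 equiv), CH2Cl2, rt; filtration; then K2CO3 (0.2 equiv), acetone, rt
Reagents that add atoms: none
Why: MnO2 oxidation of the benzylic propargylic alcohol gives the ynone, and its ortho phenoxide then adds to the terminal alkyne carbon in a 6-endo-dig oxa-Michael addition that closes ring C as the chromone, with O1 necessarily the oxygen para to the prenyl group.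

Step 6
Reactants: 11 4,6-dibromobenzene-1,3-diol
Product: 12 1,5-dibromo-2,4-bis(methoxymethoxy)benzene
Conditions: MOMCl (2.5 equiv), iPr2NEt (3 equiv), CH2Cl2, 0 °C → rt
Reagents that add atoms: chloromethyl methyl ether (MOMCl), COCCl
Why: O-alkylation of both phenols with the chloromethyl ether (Williamson-type acetal formation) is routine and gives ethers that tolerate and stabilise the aryllithiums of the next two steps.

Step 7
Reactants: 12 1,5-dibromo-2,4-bis(methoxymethoxy)benzene
Product: 14 1-bromo-2,4-bis(methoxymethoxy)-5-(3-methylbut-2-enyl)benzene, via aryllithium 13 (not isolated)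
Conditions: n-BuLi (1.0 equiv), THF, −78 °C; then CuBr·SMe2 (10 mol%), prenyl bromide (1.2 equiv), −78 → 0 °C
Reagents that add atoms: 1-bromo-3-methylbut-2-ene (prenyl bromide), CC(C)=CCBr
Why: Bromine–lithium exchange of one of the two equivalent bromides should stop after one exchange, because the aryllithium deactivates the remaining meta bromide and cannot eliminate to an aryne, and copper-assisted SN2 allylation then installs the future C5' prenyl group.

Step 8
Reactants: 14 1-bromo-2,4-bis(methoxymethoxy)-5-(3-methylbut-2-enyl)benzene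
Product: 16 [2,4-bis(methoxymethoxy)-5-(3-methylbut-2-enyl)phenyl]boronic acid, via aryllithium 15 (not isolated)
Conditions: n-BuLi (1.1 equiv), THF, −78 °C; B(OiPr)3 (1.5 equiv), −78 °C → rt; aq NH4Cl
Reagents that add atoms: triisopropyl borate, CC(C)OB(OC(C)C)OC(C)C; water, O
Why: A second bromine–lithium exchange, borylation of the aryllithium with a trialkyl borate and mild hydrolysis is the standard route to an arylboronic acid and fixes boron at the future C1'.

Step 9
Reactants: 10 5,7-bis(methoxymethoxy)-6-(3-methylbut-2-enyl)-4H-chromen-4-one; 16 [2,4-bis(methoxymethoxy)-5-(3-methylbut-2-enyl)phenyl]boronic acid (3 equiv)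
Product: 17 (2S)-2-[2,4-bis(methoxymethoxy)-5-(3-methylbut-2-enyl)phenyl]-5,7-bis(methoxymethoxy)-6-(3-methylbut-2-enyl)-2,3-dihydro-4H-chromen-4-one
Conditions: [Rh(OH)(cod)]2 (2.5 mol%), (S)-MeO-F12-BIPHEP (5.5 mol%), CH2Cl2/H2O (10:1), 30 °C
Reagents that add atoms: none
Why: The hydroxo complex of monovalent rhodium transmetalates with 16 to an aryl–rhodium species, which binds the C2=C3 bond of 10 and inserts it so that the aryl group bonds to C2 and an oxa-π-allyl rhodium enolate results, which water protonates at C3 with return of the hydroxo complex. The closest known reaction type is the Hayashi–Miyaura asymmetric 1,4-addition of arylboronic acids to chromones, which gives 2-arylchroman-4-ones. No ring is closed; the step forms the C2–C1' bond that joins ring B to the ring A/C chromone. The one new stereocentre, C2, is set by the chiral bisphosphine on rhodium (catalyst control), which should direct the aryl group to the Re face of C2 (O1 > C3 > H) and so give 2S. The step needs 1,4- over 1,2-addition, addition faster than protodeboronation, and inert prenyl groups: the 5-acetal flanking C4 and the electron-poor ligand in a non-coordinating solvent should favour the first, an excess of 16 covers the second, and unactivated trisubstituted alkenes do not insert into aryl–rhodium bonds. The neutral medium near ambient temperature should keep the new benzylic ether centre from retro-oxa-Michael opening.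

Step 10
Reactants: 17 (2S)-2-[2,4-bis(methoxymethoxy)-5-(3-methylbut-2-enyl)phenyl]-5,7-bis(methoxymethoxy)-6-(3-methylbut-2-enyl)-2,3-dihydro-4H-chromen-4-one
Product: 18 (2S)-2-[2,4-dihydroxy-5-(3-methylbut-2-enyl)phenyl]-5,7-dihydroxy-6-(3-methylbut-2-enyl)-2,3-dihydro-4H-chromen-4-one (CNP0320454.1)
Conditions: HCl (1.25 M in MeOH), 30 °C, stopped at full conversion; NaHCO3 quench
Reagents that add atoms: none
Why: Acid-catalysed transacetalisation to methanol cleaves the four aryl methoxymethyl ethers, and a short exposure to dilute methanolic acid near ambient temperature should neither protonate the prenyl alkenes nor ionise the C2–O1 bond, so the 2S configuration should be kept.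

**Compound list**

1 | 1,3-bis(methoxymethoxy)benzene | COCOc1cccc(OCOC)c1 | starting material
2 | [2,6-bis(methoxymethoxy)phenyl]lithium | [Li]c1c(OCOC)cccc1OCOC | intermediate
3 | 1,3-bis(methoxymethoxy)-2-(3-methylbut-2-enyl)benzene | COCOc1cccc(OCOC)c1CC=C(C)C | intermediate
4 | 2-[3,5-bis(methoxymethoxy)-4-(3-methylbut-2-enyl)phenyl]-4,4,5,5-tetramethyl-1,3,2-dioxaborolane | COCOc1cc(B2OC(C)(C)C(C)(C)O2)cc(OCOC)c1CC=C(C)C | intermediate
5 | 3,5-bis(methoxymethoxy)-4-(3-methylbut-2-enyl)phenol | COCOc1cc(O)cc(OCOC)c1CC=C(C)C | intermediate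
6 | 2-(hydroxymethyl)-3,5-bis(methoxymethoxy)-4-(3-methylbut-2-enyl)phenol | OCc1c(O)cc(OCOC)c(CC=C(C)C)c1OCOC | intermediate
7 | 6-hydroxy-2,4-bis(methoxymethoxy)-3-(3-methylbut-2-enyl)benzaldehyde | O=Cc1c(O)cc(OCOC)c(CC=C(C)C)c1OCOC | intermediate
8 | rac-1-[6-hydroxy-2,4-bis(methoxymethoxy)-3-(3-methylbut-2-enyl)phenyl]prop-2-yn-1-ol | C#CC(O)c1c(O)cc(OCOC)c(CC=C(C)C)c1OCOC | intermediate
9 | 1-[6-hydroxy-2,4-bis(methoxymethoxy)-3-(3-methylbut-2-enyl)phenyl]prop-2-yn-1-one | C#CC(=O)c1c(O)cc(OCOC)c(CC=C(C)C)c1OCOC | intermediate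
10 | 5,7-bis(methoxymethoxy)-6-(3-methylbut-2-enyl)-4H-chromen-4-one | O=c1ccoc2cc(OCOC)c(CC=C(C)C)c(OCOC)c12 | intermediate
11 | 4,6-dibromobenzene-1,3-diol | Oc1cc(O)c(Br)cc1Br | starting material
12 | 1,5-dibromo-2,4-bis(methoxymethoxy)benzene | COCOc1cc(OCOC)c(Br)cc1Br | intermediate
13 | [5-bromo-2,4-bis(methoxymethoxy)phenyl]lithium | [Li]c1cc(Br)c(OCOC)cc1OCOC | intermediate
14 | 1-bromo-2,4-bis(methoxymethoxy)-5-(3-methylbut-2-enyl)benzene | COCOc1cc(OCOC)c(CC=C(C)C)cc1Br | intermediate
15 | [2,4-bis(methoxymethoxy)-5-(3-methylbut-2-enyl)phenyl]lithium | [Li]c1cc(CC=C(C)C)c(OCOC)cc1OCOC | intermediate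
16 | [2,4-bis(methoxymethoxy)-5-(3-methylbut-2-enyl)phenyl]boronic acid | COCOc1cc(OCOC)c(CC=C(C)C)cc1B(O)O | intermediate
17 | (2S)-2-[2,4-bis(methoxymethoxy)-5-(3-methylbut-2-enyl)phenyl]-5,7-bis(methoxymethoxy)-6-(3-methylbut-2-enyl)-2,3-dihydro-4H-chromen-4-one | CC(C)=CCc1cc([C@@H]2CC(=O)c3c(cc(OCOC)c(CC=C(C)C)c3OCOC)O2)c(OCOC)cc1OCOC | intermediate
18 | (2S)-2-[2,4-dihydroxy-5-(3-methylbut-2-enyl)phenyl]-5,7-dihydroxy-6-(3-methylbut-2-enyl)-2,3-dihydro-4H-chromen-4-one (CNP0320454.1) | CC(C)=CCc1cc([C@@H]2CC(=O)c3c(cc(O)c(CC=C(C)C)c3O)O2)c(O)cc1O | target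

**Step count and risks**

Total step count: 10. Longest linear sequence: 7 (steps 1–5, 9, 10).

Steps most likely to fail:

1. Step 9. Protodeboronation of the electron-rich, ortho-alkoxy boronic acid may outrun its transmetalation and insertion into the donor-substituted chromone, or the ortho substituent may erode facial selectivity. The fallback closes ring C last, by an asymmetric oxa-Michael addition. It sets out from 7 and 14 and returns at 17. From 7, MeMgBr would give rac-1-[6-hydroxy-2,4-bis(methoxymethoxy)-3-(3-methylbut-2-enyl)phenyl]ethan-1-ol F1, and MnO2 would oxidise it to 1-[6-hydroxy-2,4-bis(methoxymethoxy)-3-(3-methylbut-2-enyl)phenyl]ethan-1-one F2. From 14, bromine–lithium exchange and DMF would give 2,4-bis(methoxymethoxy)-5-(3-methylbut-2-enyl)benzaldehyde F3. Claisen–Schmidt condensation (KOH, EtOH) of F2 and F3 would give the 2'-hydroxychalcone (E)-3-[2,4-bis(methoxymethoxy)-5-(3-methylbut-2-enyl)phenyl]-1-[6-hydroxy-2,4-bis(methoxymethoxy)-3-(3-methylbut-2-enyl)phenyl]prop-2-en-1-one F4. An enantioselective 6-endo oxa-Michael addition under a quinidine- or quinine-derived bifunctional thiourea, used as whichever pseudoenantiomer delivers the 2S configuration, would then close ring C to 17; the free hydroxyl is the one para to the prenyl group, so the 6-prenyl pattern is kept.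

2. Step 10. Acid may ionise the C2–O1 bond (benzylic cation stabilised by the 2',4'-dioxygenated ring B) with loss of configuration, or close a prenyl group onto a freed ortho phenol. The fallback moves the acetal cleavage to before C2 exists and ends with buffered fluoride. It sets out from 10 and 14 and returns at 18. From 10, methanolic HCl would give 5,7-dihydroxy-6-(3-methylbut-2-enyl)-4H-chromen-4-one F5, and TIPSCl/imidazole would silylate only the non-chelated hydroxyl to give 5-hydroxy-6-(3-methylbut-2-enyl)-7-(triisopropylsilyloxy)-4H-chromen-4-one F6. From 14, the same acid would give 4-bromo-6-(3-methylbut-2-enyl)benzene-1,3-diol F7, TIPSCl/imidazole would give 1-bromo-5-(3-methylbut-2-enyl)-2,4-bis(triisopropylsilyloxy)benzene F8, and Miyaura borylation (Pd(dppf)Cl2, B2pin2, KOAc, dioxane) would give 2-[5-(3-methylbut-2-enyl)-2,4-bis(triisopropylsilyloxy)phenyl]-4,4,5,5-tetramethyl-1,3,2-dioxaborolane F9. The rhodium-catalysed 1,4-addition of F9 to F6 (aq K3PO4 as activator) would give (2S)-5-hydroxy-6-(3-methylbut-2-enyl)-2-[5-(3-methylbut-2-enyl)-2,4-bis(triisopropylsilyloxy)phenyl]-7-(triisopropylsilyloxy)-2,3-dihydro-4H-chromen-4-one F10. Bu4NF buffered with AcOH in THF at 0 °C would then release 18.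

3. Step 5. The electron-rich ortho-hydroxybenzylic carbinol may ionise to an ortho-quinone methide, or the free phenol may be oxidised before the carbinol. The fallback masks the phenol and lets desilylation trigger the ring closure. It sets out from 7 and returns at 10. TBSCl/imidazole would give 6-(tert-butyldimethylsilyloxy)-2,4-bis(methoxymethoxy)-3-(3-methylbut-2-enyl)benzaldehyde F11. HC≡CMgBr would give rac-1-[6-(tert-butyldimethylsilyloxy)-2,4-bis(methoxymethoxy)-3-(3-methylbut-2-enyl)phenyl]prop-2-yn-1-ol F12. MnO2 would give 1-[6-(tert-butyldimethylsilyloxy)-2,4-bis(methoxymethoxy)-3-(3-methylbut-2-enyl)phenyl]prop-2-yn-1-one F13. Bu4NF in THF at 0 °C would free the phenoxide, which would close to 10 by 6-endo-dig oxa-Michael addition.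

**Further compounds**

F1 | step 9 | rac-1-[6-hydroxy-2,4-bis(methoxymethoxy)-3-(3-methylbut-2-enyl)phenyl]ethan-1-ol | CC(O)c1c(O)cc(OCOC)c(CC=C(C)C)c1OCOC
F2 | step 9 | 1-[6-hydroxy-2,4-bis(methoxymethoxy)-3-(3-methylbut-2-enyl)phenyl]ethan-1-one | CC(=O)c1c(O)cc(OCOC)c(CC=C(C)C)c1OCOC
F3 | step 9 | 2,4-bis(methoxymethoxy)-5-(3-methylbut-2-enyl)benzaldehyde | O=Cc1cc(CC=C(C)C)c(OCOC)cc1OCOC
F4 | step 9 | (E)-3-[2,4-bis(methoxymethoxy)-5-(3-methylbut-2-enyl)phenyl]-1-[6-hydroxy-2,4-bis(methoxymethoxy)-3-(3-methylbut-2-enyl)phenyl]prop-2-en-1-one | O=C(/C=C/c1cc(CC=C(C)C)c(OCOC)cc1OCOC)c1c(O)cc(OCOC)c(CC=C(C)C)c1OCOC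
F5 | step 10 | 5,7-dihydroxy-6-(3-methylbut-2-enyl)-4H-chromen-4-one | O=c1ccoc2cc(O)c(CC=C(C)C)c(O)c12
F6 | step 10 | 5-hydroxy-6-(3-methylbut-2-enyl)-7-(triisopropylsilyloxy)-4H-chromen-4-one | O=c1ccoc2cc(O[Si](C(C)C)(C(C)C)C(C)C)c(CC=C(C)C)c(O)c12
F7 | step 10 | 4-bromo-6-(3-methylbut-2-enyl)benzene-1,3-diol | Oc1cc(O)c(CC=C(C)C)cc1Br
F8 | step 10 | 1-bromo-5-(3-methylbut-2-enyl)-2,4-bis(triisopropylsilyloxy)benzene | CC(C)[Si](Oc1cc(O[Si](C(C)C)(C(C)C)C(C)C)c(CC=C(C)C)cc1Br)(C(C)C)C(C)C
F9 | step 10 | 2-[5-(3-methylbut-2-enyl)-2,4-bis(triisopropylsilyloxy)phenyl]-4,4,5,5-tetramethyl-1,3,2-dioxaborolane | CC(C)[Si](Oc1cc(O[Si](C(C)C)(C(C)C)C(C)C)c(CC=C(C)C)cc1B1OC(C)(C)C(C)(C)O1)(C(C)C)C(C)C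
F10 | step 10 | (2S)-5-hydroxy-6-(3-methylbut-2-enyl)-2-[5-(3-methylbut-2-enyl)-2,4-bis(triisopropylsilyloxy)phenyl]-7-(triisopropylsilyloxy)-2,3-dihydro-4H-chromen-4-one | CC(C)=CCc1cc([C@@H]2CC(=O)c3c(cc(O[Si](C(C)C)(C(C)C)C(C)C)c(CC=C(C)C)c3O)O2)c(O[Si](C(C)C)(C(C)C)C(C)C)cc1O[Si](C(C)C)(C(C)C)C(C)C
F11 | step 5 | 6-(tert-butyldimethylsilyloxy)-2,4-bis(methoxymethoxy)-3-(3-methylbut-2-enyl)benzaldehyde | O=Cc1c(O[Si](C)(C)C(C)(C)C)cc(OCOC)c(CC=C(C)C)c1OCOC
F12 | step 5 | rac-1-[6-(tert-butyldimethylsilyloxy)-2,4-bis(methoxymethoxy)-3-(3-methylbut-2-enyl)phenyl]prop-2-yn-1-ol | C#CC(O)c1c(O[Si](C)(C)C(C)(C)C)cc(OCOC)c(CC=C(C)C)c1OCOC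
F13 | step 5 | 1-[6-(tert-butyldimethylsilyloxy)-2,4-bis(methoxymethoxy)-3-(3-methylbut-2-enyl)phenyl]prop-2-yn-1-one | C#CC(=O)c1c(O[Si](C)(C)C(C)(C)C)cc(OCOC)c(CC=C(C)C)c1OCOC
A1 | direct plan | 1-[2-hydroxy-6-(2-methylbut-3-en-2-yloxy)-4-(triisopropylsilyloxy)phenyl]ethan-1-one | CC(=O)c1c(O)cc(O[Si](C(C)C)(C(C)C)C(C)C)cc1OC(C)(C)C=C
A2 | direct plan | 4-(2-methylbut-3-en-2-yloxy)-2-(triisopropylsilyloxy)benzaldehyde | O=Cc1ccc(OC(C)(C)C=C)cc1O[Si](C(C)C)(C(C)C)C(C)C
A3 | direct plan | rac-3-hydroxy-1-[2-hydroxy-6-(2-methylbut-3-en-2-yloxy)-4-(triisopropylsilyloxy)phenyl]-3-[4-(2-methylbut-3-en-2-yloxy)-2-(triisopropylsilyloxy)phenyl]propan-1-one | OC(CC(=O)c1c(O)cc(O[Si](C(C)C)(C(C)C)C(C)C)cc1OC(C)(C)C=C)c1ccc(OC(C)(C)C=C)cc1O[Si](C(C)C)(C(C)C)C(C)C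
A4 | direct plan | rac-5,4'-bis(2-methylbut-3-en-2-yloxy)-7,2'-bis(triisopropylsilyloxy)flavanone | C=CC(C)(C)Oc1ccc(C2CC(=O)c3c(cc(O[Si](C(C)C)(C(C)C)C(C)C)cc3OC(C)(C)C=C)O2)c(O[Si](C(C)C)(C(C)C)C(C)C)c1
A5 | direct plan | (2S)-5,4'-dihydroxy-6,5'-bis(3-methylbut-2-enyl)-7,2'-bis(triisopropylsilyloxy)flavanone | CC(C)=CCc1cc([C@@H]2CC(=O)c3c(cc(O[Si](C(C)C)(C(C)C)C(C)C)c(CC=C(C)C)c3O)O2)c(O[Si](C(C)C)(C(C)C)C(C)C)cc1O
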